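## Analysis of the target

The target, (1R,2S,3R)-1-(3,4-dimethoxyphenyl)-4-(4-hydroxy-3-methoxyphenyl)-2,3-dimethylbutyl acetate, is a 7-acetoxy-8,8′-lignan. Lignan numbering is used below: the butane chain is C7–C8–C8′–C7′, with methyl C9 on C8 and methyl C9′ on C8′; C7 carries the acetoxy group and the 3,4-dimethoxyphenyl ring, and C7′ is a CH2 bonded to C1′ of the 4-hydroxy-3-methoxyphenyl ring.

- There is no ring besides the two arenes, so all stereocontrol is acyclic.
- The three stereocentres are contiguous: C7 (R), C8 (S), C8′ (R). In the zigzag of C7′–C8′–C8–C7 the substituents C9′, C9 and OAc lie on one side (7,8-syn and 8,8′-syn).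
- The acetate sits on an electron-rich benzylic carbon. Acid, Lewis acid or hydrogenolysis would ionise or cleave C7–O, with epimerisation or Friedel–Crafts closure onto the other ring.
- The free phenol is acylated faster than the C7 hydroxyl. It must be masked during acetylation and released under conditions that spare the ester.
- C7′ carries no heteroatom. Any route that brings it in as a carbonyl must later deoxygenate it next to an equally benzylic C7–O.
- The hardest centre is C8′: it is flanked only by carbon and its two substituents (methyl, arylmethyl) are similar in size.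
- The feature that the route uses: the five carbons C7′–C8′(C9′)–C8–C9 form the branched C5 skeleton of isoprene. The target is that unit hydroarylated across C7′/C8′ and hydro(hydroxybenzyl)ated across C9/C8.

## Retrosynthetic reasoning

**12 ⇒ 11.** The last bond cut is the aryl O–Si bond. The phenol stays masked until after acetylation, and a silyl ether is chosen because a buffered fluoride source removes it without touching the benzylic acetate; hydrogenolysis or acid would not be safe.

**11 ⇒ 10.** The C7 O–acetyl bond is cut. With the phenol masked, acylation of the single free hydroxyl is unambiguous and touches no stereocentre.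

**10 ⇒ 7 + 2 (key disconnection).** The C7′–C1′ bond is cut and the hydrogen on C8′ is removed with it, giving the 1,1-disubstituted alkene 7 and the aryl bromide 2.
- Why here: C7′ is the one chain carbon that never needs oxygen, so an aryl–C(sp3) coupling avoids any carbonyl or deoxygenation at this position.
- What is gained: the hardest stereocentre disappears into an alkene, and the precursor 7 has only two stereocentres and fourteen carbons.
- What the forward step must do: add hydride to C8′ and the arene to C7′, anti-Markovnikov, with control of C8′ in the presence of C7 and C8.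

**7 ⇒ 4 + 5.** The C7–C8 bond is cut. 7 is a homoallylic alcohol, so it comes from aldehyde 5 and the (Z)-allylsilane 4. The forward allylation must pass through a closed transition state that turns the Z geometry into the 7,8-syn relationship, with a chiral catalyst fixing the absolute configuration of both centres.

**4 ⇒ 3.** A 1,4-addition of Si–H across diene 3 gives 4. All five carbons C7′, C8′, C9′, C8 and C9 come from 3 in the correct oxidation state.

**2 ⇒ 1.** The O–Si bond is cut; 2 is the silyl ether of the commercial bromophenol 1.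

## Alternatives that were turned down

**Alternative 1:** the textbook route, cutting C7–C8 with a chiral auxiliary.
- Forward key step: Evans syn-aldol of the boron enolate of the propionyl imide A1 with 5, giving A2 with C7 and C8 set.
- Why turned down: the acyl carbon of A2 is C8′. It would have to be converted into a CH bearing C9′ and the arylmethyl group by amide exchange, addition of a benzylic organometallic, methylenation and hydrogenation. That is four operations on a β-hydroxy carbonyl prone to retro-aldol, with a stoichiometric auxiliary and about nine steps in all. C8′ would be set last on an exo-methylene compound, where a hydroxyl-directed hydrogenation is expected to deliver hydrogen syn to C7, the wrong face, so protecting-group steps would be added. Step 3 of the chosen route forms the same bond with a catalyst and with C8′ already at the right oxidation level.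

**Alternative 2:** a cyclic template, cutting both aryl–carbon bonds back to anhydride A3.
- Forward key step: aryl Grignard addition to A3 and enantioselective reduction give butenolide A4; hydrogenation anti to the aryl group, then epimerisation next to the carbonyl, give lactone A5 with C7, C8 and C8′ set on the ring. A second aryl-metal is then added to the lactone carbonyl (C7′).
- Why turned down: C7′ arrives as a carbonyl and must be reduced to CH2 next to the C7–O bond, which is just as benzylic and just as electron-rich. Ionic hydrogenation and hydrogenolysis cannot tell the two apart, and the hydroxy ketone closes to a tetrahydrofuran under acid. The only selective handle, a quinone methide of the free phenol, would be trapped by the C7 alkoxide. The asymmetric reduction would have to distinguish an aryl from a tetrasubstituted alkenyl group of similar size. The count is about nine steps.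

**Alternative 3:** a three-component coupling, cutting C7–C8 and C8′–C9′ at once.
- Forward key step: nickel-catalysed alkylative coupling of 5, alkyne A6 and a methylzinc reagent gives the tetrasubstituted allylic alcohol A7; a hydroxyl-directed hydrogenation then sets C8 and C8′ together by syn addition.
- Why turned down: syn addition to the E alkene does give the 8,8′-syn pair. But allylic 1,3-strain with the methyl on C8′ holds C7–H in the alkene plane, and the hydroxyl then delivers hydrogen from its own face, which gives the 7,8-anti relationship, the wrong diastereomer. Correction would need oxidation and an anti-Felkin reduction. The two alkyne termini (methyl and arylmethyl) are also poorly differentiated in the insertion.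

Key step: step 4

Assumption: the enantiomer named for each chiral controller (the bisphosphoramide in step 3, DTBM-SEGPHOS in step 4, the diamine in reagent F6) is taken to give the facial sense stated; if one induces the opposite sense, its mirror image is used and nothing else changes.

## Route

Step 1
Reactants: 1 4-bromo-2-methoxyphenol
Product: 2 (4-bromo-2-methoxyphenoxy)tri(propan-2-yl)silane
Conditions: TIPSCl, imidazole, DMF, rt
Reagents that add atoms: chlorotri(propan-2-yl)silane, CC(C)[Si](Cl)(C(C)C)C(C)C
Why: Silylation of a phenol with a bulky silyl chloride and imidazole. The aryl TIPS ether should survive the silanolate base, the copper hydride and the acylation that follow, and fluoride removes it at the end without touching the benzylic acetate.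

Step 2
Reactants: 3 isoprene (2-methylbuta-1,3-diene)
Product: 4 trichloro[(2Z)-2-methylbut-2-en-1-yl]silane
Conditions: HSiCl3, Pd(PPh3)4 (cat.), neat, sealed vessel, 70 °C; distillation
Reagents that add atoms: trichlorosilane, Cl[SiH](Cl)Cl
Why: Palladium(0)-catalysed 1,4-hydrosilylation of a 1,3-diene, known for this diene: hydrogen goes to C4 of the s-cis diene and silicon to the less hindered terminus C1 of the π-allyl complex, which should give the Z allylsilane. No stereocentre is formed; the Z geometry is what step 3 converts into the 7,8-syn relationship.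

Step 3
Reactants: 4 trichloro[(2Z)-2-methylbut-2-en-1-yl]silane; 5 3,4-dimethoxybenzaldehyde
Product: 7 (1R,2S)-1-(3,4-dimethoxyphenyl)-2,3-dimethylbut-3-en-1-ol, via trichlorosilyl ether 6 (not isolated)
Conditions: (S,S)-2,2′-bipyrrolidine-derived bisphosphoramide with pentane-1,5-diyl linker (5 mol %), iPr2NEt, CH2Cl2, −78 °C; then sat. aq. NaHCO3
Reagents that add atoms: none
Why: Lewis-base-catalysed carbonyl allylation with an allylic trichlorosilane (Sakurai-type allylation through a hexacoordinate siliconate). The closed chair-like transition state places the aryl group equatorial and the Z γ-methyl group axial, so the 7,8-syn product should form. The catalyst selects the Re face of 5, which fixes C7 as R and with it C8 as S; hydrogencarbonate work-up hydrolyses 6.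

Step 4
Reactants: 7 (1R,2S)-1-(3,4-dimethoxyphenyl)-2,3-dimethylbut-3-en-1-ol; 2 (4-bromo-2-methoxyphenoxy)tri(propan-2-yl)silane
Product: 10 (1R,2S,3R)-1-(3,4-dimethoxyphenyl)-4-{3-methoxy-4-[tri(propan-2-yl)silyloxy]phenyl}-2,3-dimethylbutan-1-ol, via alkene silyl ether 8 (not isolated), via coupled silyl ether 9 (not isolated)
Conditions: Cu(OAc)2/(R)-DTBM-SEGPHOS (5 mol %), MePh2SiH (3.2 equiv), THF, rt (H2 evolves); then 2, [Pd(cinnamyl)Cl]2/BrettPhos (2/4.4 mol %), NaOTMS (2 equiv), 40 °C; then K2CO3 (cat.), MeOH, 0 °C
Reagents that add atoms: none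
Why: Copper hydride/palladium dual-catalysed anti-Markovnikov hydroarylation of a 1,1-disubstituted alkene, a known reaction type for aryl bromides that gives arenes with a β-stereocentre; no ring is closed. The ligated copper hydride first silylates the hydroxyl of 7 with loss of hydrogen (8), which masks it against palladium-mediated oxidation. Syn-hydrocupration of 8 puts copper on the terminal carbon C7′ and hydride on C8′; the substrate secures this regiochemistry, because only the unsubstituted terminus can carry the bulky copper. The primary alkylcopper transmetalates to the arylpalladium bromide formed from 2, reductive elimination forms C7′–C1′, and silanolate plus hydrosilane return copper bromide to copper hydride. The new stereocentre C8′ is set in the hydrocupration under ligand control: hydride must reach the Si face of C8′ (C8 > C7′ > CH3), which gives 3R. The handle for the ligand is the large size difference between the two geminal groups on C8′, a methyl group and the branched C8 substituent. C7 and C8 are not touched, because neither the alkylcopper nor the alkylpalladium has a pathway to epimerise them. Methanolysis of the labile silyl ether 9 on work-up should return the free alcohol 10 with the aryl silyl ether intact.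

Step 5
Reactants: 10 (1R,2S,3R)-1-(3,4-dimethoxyphenyl)-4-{3-methoxy-4-[tri(propan-2-yl)silyloxy]phenyl}-2,3-dimethylbutan-1-ol
Product: 11 (1R,2S,3R)-1-(3,4-dimethoxyphenyl)-4-{3-methoxy-4-[tri(propan-2-yl)silyloxy]phenyl}-2,3-dimethylbutyl acetate
Conditions: Ac2O, pyridine, DMAP (cat.), CH2Cl2, 0 °C to rt
Reagents that add atoms: acetic anhydride, CC(=O)OC(C)=O
Why: DMAP-catalysed acylation of the secondary benzylic alcohol under basic conditions, which avoid ionisation at C7. The phenol is masked, so only the C7 hydroxyl can react and no stereocentre is touched.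

Step 6
Reactants: 11 (1R,2S,3R)-1-(3,4-dimethoxyphenyl)-4-{3-methoxy-4-[tri(propan-2-yl)silyloxy]phenyl}-2,3-dimethylbutyl acetate
Product: 12 (1R,2S,3R)-1-(3,4-dimethoxyphenyl)-4-(4-hydroxy-3-methoxyphenyl)-2,3-dimethylbutyl acetate
Conditions: TBAF, AcOH, THF, 0 °C
Reagents that add atoms: none
Why: Fluoride cleaves the aryl O–Si bond, driven by Si–F bond formation. Acetic acid protonates the phenoxide so that acetyl transfer and ester hydrolysis should not occur, and the neutral, non-reducing conditions leave the benzylic C7–O bond and all three stereocentres alone.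

## Compound list

1 | 4-bromo-2-methoxyphenol | COc1cc(Br)ccc1O | starting material
2 | (4-bromo-2-methoxyphenoxy)tri(propan-2-yl)silane | COc1cc(Br)ccc1O[Si](C(C)C)(C(C)C)C(C)C | intermediate
3 | isoprene (2-methylbuta-1,3-diene) | C=CC(C)=C | starting material
4 | trichloro[(2Z)-2-methylbut-2-en-1-yl]silane | C/C=C(C)\C[Si](Cl)(Cl)Cl | intermediate
5 | 3,4-dimethoxybenzaldehyde | COc1ccc(C=O)cc1OC | starting material
6 | trichloro{[(1R,2S)-1-(3,4-dimethoxyphenyl)-2,3-dimethylbut-3-en-1-yl]oxy}silane | C=C(C)[C@H](C)[C@@H](O[Si](Cl)(Cl)Cl)c1ccc(OC)c(OC)c1 | intermediate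
7 | (1R,2S)-1-(3,4-dimethoxyphenyl)-2,3-dimethylbut-3-en-1-ol | C=C(C)[C@H](C)[C@@H](O)c1ccc(OC)c(OC)c1 | intermediate
8 | {[(1R,2S)-1-(3,4-dimethoxyphenyl)-2,3-dimethylbut-3-en-1-yl]oxy}(methyl)diphenylsilane | C=C(C)[C@H](C)[C@@H](O[Si](C)(c1ccccc1)c1ccccc1)c1ccc(OC)c(OC)c1 | intermediate
9 | {[(1R,2S,3R)-1-(3,4-dimethoxyphenyl)-4-{3-methoxy-4-[tri(propan-2-yl)silyloxy]phenyl}-2,3-dimethylbutyl]oxy}(methyl)diphenylsilane | COc1cc(C[C@@H](C)[C@H](C)[C@@H](O[Si](C)(c2ccccc2)c2ccccc2)c2ccc(OC)c(OC)c2)ccc1O[Si](C(C)C)(C(C)C)C(C)C | intermediate
10 | (1R,2S,3R)-1-(3,4-dimethoxyphenyl)-4-{3-methoxy-4-[tri(propan-2-yl)silyloxy]phenyl}-2,3-dimethylbutan-1-ol | COc1cc(C[C@@H](C)[C@H](C)[C@@H](O)c2ccc(OC)c(OC)c2)ccc1O[Si](C(C)C)(C(C)C)C(C)C | intermediate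
11 | (1R,2S,3R)-1-(3,4-dimethoxyphenyl)-4-{3-methoxy-4-[tri(propan-2-yl)silyloxy]phenyl}-2,3-dimethylbutyl acetate | COc1cc(C[C@@H](C)[C@H](C)[C@@H](OC(C)=O)c2ccc(OC)c(OC)c2)ccc1O[Si](C(C)C)(C(C)C)C(C)C | intermediate
12 | (1R,2S,3R)-1-(3,4-dimethoxyphenyl)-4-(4-hydroxy-3-methoxyphenyl)-2,3-dimethylbutyl acetate | COc1cc(C[C@@H](C)[C@H](C)[C@@H](OC(C)=O)c2ccc(OC)c(OC)c2)ccc1O | target

## Step count, longest linear sequence, least certain steps

Total step count: 6. Longest linear sequence: 5 steps (3 → 4 → 7 → 10 → 11 → 12); step 1 is a one-step side branch.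

**Step 4 (key step).** The most likely failure is poor facial selectivity in the hydrocupration, a mismatched case.
- Cause: on its own, the allylic centre C8 prefers a transition state with C8–H inside and the C7 substituent anti to the incoming metal hydride. That delivers hydride to the Re face of C8′ and leads to the 3S epimer, so the ligand must override the substrate.
- Second effect: the branching next to the alkene slows insertion, so reduction of the aryl bromide can compete.
- Fallback (known chemistry; the aryl group is attached first and C8′ is set last under substrate control). It sets out from 3, uses 2 and 5, and returns at 11.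
  - 3 is metalated at its methyl group (LDA/KOtBu, THF, −78 °C), transmetalated with ZnCl2 and joined to 2 by Negishi coupling (Pd/SPhos) to give the diene {2-methoxy-4-(2-methylidenebut-3-en-1-yl)phenoxy}tri(propan-2-yl)silane F1.
  - Palladium-catalysed 1,4-hydrosilylation as in step 2 gives trichloro[(2Z)-2-({3-methoxy-4-[tri(propan-2-yl)silyloxy]phenyl}methyl)but-2-en-1-yl]silane F2.
  - Addition to 5 under the conditions of step 3 gives the trichlorosilyl ether trichloro{[(1R,2S)-1-(3,4-dimethoxyphenyl)-3-({3-methoxy-4-[tri(propan-2-yl)silyloxy]phenyl}methyl)-2-methylbut-3-en-1-yl]oxy}silane F3 and, after work-up, (1R,2S)-1-(3,4-dimethoxyphenyl)-3-({3-methoxy-4-[tri(propan-2-yl)silyloxy]phenyl}methyl)-2-methylbut-3-en-1-ol F4.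
  - Acetylation as in step 5 gives (1R,2S)-1-(3,4-dimethoxyphenyl)-3-({3-methoxy-4-[tri(propan-2-yl)silyloxy]phenyl}methyl)-2-methylbut-3-en-1-yl acetate F5.
  - Hydrogenation of F5 with H2 and RhCl(PPh3)3 in benzene should give 11. In F5 the two groups on C8′ are exchanged relative to 7 (arylmethyl in place, the methylene becoming C9′), so the same steric preference of C8 that works against step 4 now delivers hydrogen in the 3R sense.

**Step 3.** The most likely failures are erosion of enantioselectivity through a poorly organised background addition of the 2-substituted allylsilane, and ionisation of the electron-rich benzylic silyl ether with loss of the C7–O bond.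
- Fallback (reagent control by a covalently bound chiral diamine in place of an external catalyst). It sets out from 4, uses 5, and returns at 7.
  - 4 is condensed with (1S,2S)-N,N′-bis(4-bromobenzyl)cyclohexane-1,2-diamine and DBU in CH2Cl2 to give the strained reagent (3aS,7aS)-1,3-bis[(4-bromophenyl)methyl]-2-chloro-2-[(2Z)-2-methylbut-2-en-1-yl]octahydro-1H-1,3,2-benzodiazasilole F6.
  - F6 adds to 5 (Sc(OTf)3 cat., CH2Cl2, 0 °C) through the same closed transition state to give the silyl ether (3aS,7aS)-1,3-bis[(4-bromophenyl)methyl]-2-chloro-2-{[(1R,2S)-1-(3,4-dimethoxyphenyl)-2,3-dimethylbut-3-en-1-yl]oxy}octahydro-1H-1,3,2-benzodiazasilole F7.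
  - Aqueous work-up hydrolyses F7 to 7.

**Step 6.** The most likely failure is transfer or hydrolysis of the benzylic acetyl group once fluoride releases the phenoxide.
- Fallback (the phenol is unmasked before acylation and the two esters are told apart at the end by reactivity). It sets out from 10 and returns at 12.
  - TBAF in THF converts 10 into the diol 4-[(2R,3S,4R)-4-(3,4-dimethoxyphenyl)-4-hydroxy-2,3-dimethylbutyl]-2-methoxyphenol F8.
  - Ac2O/pyridine/DMAP acylates both hydroxyls to give 4-[(2R,3S,4R)-4-(acetyloxy)-4-(3,4-dimethoxyphenyl)-2,3-dimethylbutyl]-2-methoxyphenyl acetate F9.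
  - NH4OAc in aqueous methanol at rt should cleave only the more electrophilic aryl acetate and give 12.

## Further compounds

F1 | step 4 | {2-methoxy-4-(2-methylidenebut-3-en-1-yl)phenoxy}tri(propan-2-yl)silane | C=CC(=C)Cc1ccc(O[Si](C(C)C)(C(C)C)C(C)C)c(OC)c1
F2 | step 4 | trichloro[(2Z)-2-({3-methoxy-4-[tri(propan-2-yl)silyloxy]phenyl}methyl)but-2-en-1-yl]silane | C/C=C(Cc1ccc(O[Si](C(C)C)(C(C)C)C(C)C)c(OC)c1)\C[Si](Cl)(Cl)Cl
F3 | step 4 | trichloro{[(1R,2S)-1-(3,4-dimethoxyphenyl)-3-({3-methoxy-4-[tri(propan-2-yl)silyloxy]phenyl}methyl)-2-methylbut-3-en-1-yl]oxy}silane | C=C(Cc1ccc(O[Si](C(C)C)(C(C)C)C(C)C)c(OC)c1)[C@H](C)[C@@H](O[Si](Cl)(Cl)Cl)c1ccc(OC)c(OC)c1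
F4 | step 4 | (1R,2S)-1-(3,4-dimethoxyphenyl)-3-({3-methoxy-4-[tri(propan-2-yl)silyloxy]phenyl}methyl)-2-methylbut-3-en-1-ol | C=C(Cc1ccc(O[Si](C(C)C)(C(C)C)C(C)C)c(OC)c1)[C@H](C)[C@@H](O)c1ccc(OC)c(OC)c1
F5 | step 4 | (1R,2S)-1-(3,4-dimethoxyphenyl)-3-({3-methoxy-4-[tri(propan-2-yl)silyloxy]phenyl}methyl)-2-methylbut-3-en-1-yl acetate | C=C(Cc1ccc(O[Si](C(C)C)(C(C)C)C(C)C)c(OC)c1)[C@H](C)[C@@H](OC(C)=O)c1ccc(OC)c(OC)c1
F6 | step 3 | (3aS,7aS)-1,3-bis[(4-bromophenyl)methyl]-2-chloro-2-[(2Z)-2-methylbut-2-en-1-yl]octahydro-1H-1,3,2-benzodiazasilole | C/C=C(C)\C[Si]1(Cl)N(Cc2ccc(Br)cc2)[C@H]2CCCC[C@@H]2N1Cc1ccc(Br)cc1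
F7 | step 3 | (3aS,7aS)-1,3-bis[(4-bromophenyl)methyl]-2-chloro-2-{[(1R,2S)-1-(3,4-dimethoxyphenyl)-2,3-dimethylbut-3-en-1-yl]oxy}octahydro-1H-1,3,2-benzodiazasilole | C=C(C)[C@H](C)[C@@H](O[Si]1(Cl)N(Cc2ccc(Br)cc2)[C@H]2CCCC[C@@H]2N1Cc1ccc(Br)cc1)c1ccc(OC)c(OC)c1
F8 | step 6 | 4-[(2R,3S,4R)-4-(3,4-dimethoxyphenyl)-4-hydroxy-2,3-dimethylbutyl]-2-methoxyphenol | COc1cc(C[C@@H](C)[C@H](C)[C@@H](O)c2ccc(OC)c(OC)c2)ccc1O
F9 | step 6 | 4-[(2R,3S,4R)-4-(acetyloxy)-4-(3,4-dimethoxyphenyl)-2,3-dimethylbutyl]-2-methoxyphenyl acetate | COc1cc(C[C@@H](C)[C@H](C)[C@@H](OC(C)=O)c2ccc(OC)c(OC)c2)ccc1OC(C)=O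
A1 | alternative 1 | (4R)-4-benzyl-3-propanoyl-1,3-oxazolidin-2-one | CCC(=O)N1[C@H](Cc2ccccc2)COC1=O
A2 | alternative 1 | (4R)-4-benzyl-3-[(2R,3R)-3-(3,4-dimethoxyphenyl)-3-hydroxy-2-methylpropanoyl]-1,3-oxazolidin-2-one | O=C1OC[C@@H](Cc2ccccc2)N1C(=O)[C@H](C)[C@@H](O)c1ccc(OC)c(OC)c1
A3 | alternative 2 | 3,4-dimethylfuran-2,5-dione | CC1=C(C)C(=O)OC1=O
A4 | alternative 2 | (5S)-5-(3,4-dimethoxyphenyl)-3,4-dimethylfuran-2(5H)-one | CC1=C(C)[C@@H](OC1=O)c1ccc(OC)c(OC)c1
A5 | alternative 2 | (3S,4S,5R)-5-(3,4-dimethoxyphenyl)-3,4-dimethyloxolan-2-one | O=C1[C@@H](C)[C@H](C)[C@@H](O1)c1ccc(OC)c(OC)c1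
A6 | alternative 3 | [4-(but-2-yn-1-yl)-2-methoxyphenoxy]tri(propan-2-yl)silane | CC#CCc1ccc(O[Si](C(C)C)(C(C)C)C(C)C)c(OC)c1
A7 | alternative 3 | (1S,2E)-1-(3,4-dimethoxyphenyl)-4-{3-methoxy-4-[tri(propan-2-yl)silyloxy]phenyl}-2,3-dimethylbut-2-en-1-ol | O[C@@H](c1ccc(OC)c(OC)c1)/C(C)=C(\C)Cc1ccc(O[Si](C(C)C)(C(C)C)C(C)C)c(OC)c1
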